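**Assumption:** the SMILES is taken literally: lactone (3S,4S); the arm on the C3‑benzyl ring (ring A) is (1S,2R) (syn), the arm on the C4‑benzyl ring (ring B) is (1S,2S) (anti).

## Retrosynthetic overview

1. Target ⇐ debenzylation and acetonide removal of a trans‑(3S,4S)‑dibenzylbutyrolactone whose two aryl rings carry the protected 2‑aryl‑1,3‑diol arms.
2. Lactone core ⇐ one‑pot union of three pieces: an aryl Grignard (ring B) opens a cyclopropane‑fused lactone, and the resulting enolate is benzylated by a ring A benzylic bromide; demethoxycarbonylation then sets the trans relationship.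
3. Cyclopropane‑fused lactone ⇐ (S)‑epichlorohydrin + dimethyl malonate; the cyclopropane and the γ‑lactone form in the same operation and fix C4.
4. Both arms ⇐ one common arylacetyl oxazolidinone and O‑benzylvanillin: boron syn‑aldol for ring A, magnesium‑catalysed anti‑aldol for ring B.
5. Ring order: the two protective dioxane rings (one per arm), then cyclopropane + lactone together, then the cyclopropane is opened and the lactone kept; the dioxanes are removed at the end.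

## Route

Step 1
Reactants: 1 5-bromo-2-hydroxy-3-methoxybenzaldehyde
Product: 2 2-(benzyloxy)-5-bromo-3-methoxybenzaldehyde
Conditions: BnBr, K2CO3, DMF, 60 °C
Reagents that add atoms: benzyl bromide, BrCc1ccccc1
Why: Williamson ether synthesis on the phenoxide protects the phenol as a benzyl ether that survives every later step and is removed by hydrogenolysis at the end.

Step 2
Reactants: 2 2-(benzyloxy)-5-bromo-3-methoxybenzaldehyde
Product: 3 1-[2-(benzyloxy)-5-bromo-3-methoxyphenyl]-2,2,2-trichloroethan-1-ol (racemic)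
Conditions: CHCl3 (solvent), DBU (1 equiv), 0 °C to rt
Reagents that add atoms: chloroform, ClC(Cl)Cl
Why: Amidine‑promoted addition of the trichloromethyl anion to a non‑enolisable aldehyde (Corey–Link‑type carbinol formation); the new stereocentre is destroyed in step 3, so the racemate is used.

Step 3
Reactants: 3 1-[2-(benzyloxy)-5-bromo-3-methoxyphenyl]-2,2,2-trichloroethan-1-ol
Product: 6 [2-(benzyloxy)-5-bromo-3-methoxyphenyl]acetic acid, via dichloroepoxide 4 (not isolated), via acyl chloride 5 (not isolated)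
Conditions: NaBH4, NaOH, t-BuOH/H2O, 55 °C; then aq. HCl
Reagents that add atoms: sodium hydroxide, [Na+].[OH-]
Why: Reductive Jocic–Reeve homologation, in which the alkoxide closes to the gem‑dichloroepoxide, hydride opens it at the benzylic carbon and the resulting acyl chloride is hydrolysed, giving the arylacetic acid in one operation without touching the aryl bromide.

Step 4
Reactants: 6 [2-(benzyloxy)-5-bromo-3-methoxyphenyl]acetic acid; 7 (S)-4-benzyloxazolidin-2-one
Product: 9 (S)-4-benzyl-3-{[2-(benzyloxy)-5-bromo-3-methoxyphenyl]acetyl}oxazolidin-2-one, via mixed pivalic anhydride 8 (not isolated)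
Conditions: PivCl, Et3N, THF, −20 °C; then 7, LiCl, rt
Reagents that add atoms: none
Why: One‑pot mixed‑anhydride N‑acylation of the Evans auxiliary, with the hindered pivaloyl carbonyl directing attack to the arylacetyl carbonyl.

Step 5
Reactants: 9 (S)-4-benzyl-3-{[2-(benzyloxy)-5-bromo-3-methoxyphenyl]acetyl}oxazolidin-2-one; 10 4-(benzyloxy)-3-methoxybenzaldehyde
Product: 12 (S)-4-benzyl-3-{(2S,3S)-2-[2-(benzyloxy)-5-bromo-3-methoxyphenyl]-3-[4-(benzyloxy)-3-methoxyphenyl]-3-hydroxypropanoyl}oxazolidin-2-one, via Z-boron enolate 11 (not isolated)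
Conditions: Bu2BOTf, i-Pr2NEt, CH2Cl2, −78 to 0 °C; 10, −78 to 0 °C; then pH 7 buffer, MeOH, 30% H2O2, 0 °C
Reagents that add atoms: none
Why: Evans syn‑aldol reaction, in which the Z‑dibutylboron enolate reacts through a closed Zimmerman–Traxler chair with the auxiliary carbonyl turned away, so the (S)‑auxiliary sets both new centres as (2S,3S), the syn arm of ring A.

Step 6
Reactants: 12 the syn aldol adduct
Product: 13 (1S,2R)-2-[2-(benzyloxy)-5-bromo-3-methoxyphenyl]-1-[4-(benzyloxy)-3-methoxyphenyl]propane-1,3-diol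
Conditions: LiBH4, THF, MeOH (1 equiv), 0 °C
Reagents that add atoms: none
Why: Reductive cleavage of the N‑acyl oxazolidinone by LiBH4 gives the primary alcohol without epimerisation (the change of descriptor at C2 is only a CIP priority change) and leaves the aryl bromide intact.

Step 7
Reactants: 13 the (1S,2R)-diol
Product: 14 (4S,5R)-5-[2-(benzyloxy)-5-bromo-3-methoxyphenyl]-4-[4-(benzyloxy)-3-methoxyphenyl]-2,2-dimethyl-1,3-dioxane
Conditions: Me2C(OMe)2, PPTS (cat.), CH2Cl2, rt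
Reagents that add atoms: 2,2-dimethoxypropane, COC(C)(C)OC
Why: Acid‑catalysed ketal exchange ties the 1,3‑diol up as an acetonide under conditions too mild to ionise the benzylic carbinol, so both centres are retained.

Step 8
Reactants: 14 the cis acetonide
Product: 17 {4-(benzyloxy)-3-[(4S,5R)-4-[4-(benzyloxy)-3-methoxyphenyl]-2,2-dimethyl-1,3-dioxan-5-yl]-5-methoxyphenyl}methanol, via aryllithium 15 (not isolated), via aldehyde 16 (not isolated)
Conditions: n-BuLi, THF, −78 °C; DMF, −78 to 0 °C; then MeOH, NaBH4, 0 °C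
Reagents that add atoms: N,N-dimethylformamide, CN(C)C=O
Why: Bromine–lithium exchange, Bouveault formylation and in‑flask borohydride reduction convert the aryl bromide into the benzylic alcohol without touching the acetonide or benzyl ethers.

Step 9
Reactants: 17 the benzylic alcohol
Product: 18 (4S,5R)-5-[2-(benzyloxy)-5-(bromomethyl)-3-methoxyphenyl]-4-[4-(benzyloxy)-3-methoxyphenyl]-2,2-dimethyl-1,3-dioxane
Conditions: CBr4, PPh3, CH2Cl2, 0 °C (used crude)
Reagents that add atoms: carbon tetrabromide, BrC(Br)(Br)Br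
Why: Appel bromination under neutral conditions gives the electron‑rich benzylic bromide without acid that would endanger the acetonide.

Step 10
Reactants: 9 the arylacetyl imide; 10 4-(benzyloxy)-3-methoxybenzaldehyde
Product: 20 (S)-4-benzyl-3-{(2R,3S)-2-[2-(benzyloxy)-5-bromo-3-methoxyphenyl]-3-[4-(benzyloxy)-3-methoxyphenyl]-3-hydroxypropanoyl}oxazolidin-2-one, via trimethylsilyl ether 19 (not isolated)
Conditions: MgCl2 (20 mol%), Et3N, TMSCl, EtOAc, 23 °C; then 1 M HCl, THF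
Reagents that add atoms: none
Why: Evans magnesium halide‑catalysed direct anti‑aldol reaction, in which the chelated magnesium Z‑enolate is attacked on the face away from the auxiliary benzyl group (the same face as in auxiliary alkylations) through a boat‑like transition state, giving the (2R,3S) anti adduct that carries the ring B arm, with silylation turning the catalyst over and protecting the adduct from retro‑aldol.

Step 11
Reactants: 20 the anti aldol adduct
Product: 21 (1S,2S)-2-[2-(benzyloxy)-5-bromo-3-methoxyphenyl]-1-[4-(benzyloxy)-3-methoxyphenyl]propane-1,3-diol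
Conditions: LiBH4, THF, MeOH (1 equiv), 0 °C
Reagents that add atoms: none
Why: Reductive removal of the auxiliary by LiBH4 as in step 6, with both stereocentres unchanged.

Step 12
Reactants: 21 the (1S,2S)-diol
Product: 22 (4S,5S)-5-[2-(benzyloxy)-5-bromo-3-methoxyphenyl]-4-[4-(benzyloxy)-3-methoxyphenyl]-2,2-dimethyl-1,3-dioxane
Conditions: Me2C(OMe)2, PPTS (cat.), CH2Cl2, rt
Reagents that add atoms: 2,2-dimethoxypropane, COC(C)(C)OC
Why: Acid‑catalysed ketal exchange gives the trans (diequatorial) acetonide, which tolerates the organometallic chemistry of step 14.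

Step 13
Reactants: 23 (S)-2-(chloromethyl)oxirane; 24 dimethyl malonate
Product: 27 methyl (1R,5S)-2-oxo-3-oxabicyclo[3.1.0]hexane-1-carboxylate, via epoxy malonate 25 (not isolated), via cyclopropyl carbinol 26 (not isolated)
Conditions: NaOMe (1.0 equiv), MeOH, 0 °C to reflux
Reagents that add atoms: none
Why: Double alkylation of malonate by epichlorohydrin followed by lactonisation, in which the malonate anion opens the epoxide at CH2, the alkoxide displaces chloride to give epoxide 25, a second deprotonation closes the cyclopropane by 3‑exo‑tet attack with inversion, and the cis CH2O− lactonises, so the cyclopropane and the γ‑lactone form in one flask and the (S)‑epichlorohydrin centre becomes C5 (S), the future C4 (S) of the target.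

Step 14
Reactants: 22 the trans acetonide aryl bromide; 27 the bicyclic lactone; 18 the benzylic bromide
Product: 31 methyl (3S,4S)-3-{[4-(benzyloxy)-3-methoxy-5-((4S,5R)-4-[4-(benzyloxy)-3-methoxyphenyl]-2,2-dimethyl-1,3-dioxan-5-yl)phenyl]methyl}-4-{[4-(benzyloxy)-3-methoxy-5-((4S,5S)-4-[4-(benzyloxy)-3-methoxyphenyl]-2,2-dimethyl-1,3-dioxan-5-yl)phenyl]methyl}-2-oxooxolane-3-carboxylate, via aryllithium 28 (not isolated), via arylmagnesium bromide 29 (not isolated), via magnesium enolate 30 (not isolated)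
Conditions: 22, n-BuLi, THF, −78 °C; MgBr2·OEt2, −78 to −30 °C; CuBr·SMe2 (15 mol%), 27, −30 to 0 °C; then 18, DMPU, 0 °C to rt
Reagents that add atoms: none
Why: Copper‑catalysed homoconjugate addition of the aryl Grignard to the doubly activated cyclopropane occurs at the unhindered CH2 (C5 is untouched, so C4 stays S), and the malonate‑type enolate released is C‑benzylated in the same flask anti to the C4 substituent (tandem three‑component coupling).

Step 15
Reactants: 31 the quaternary lactone ester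
Product: 34 (3S,4S)-3-{[4-(benzyloxy)-3-methoxy-5-((4S,5R)-4-[4-(benzyloxy)-3-methoxyphenyl]-2,2-dimethyl-1,3-dioxan-5-yl)phenyl]methyl}-4-{[4-(benzyloxy)-3-methoxy-5-((4S,5S)-4-[4-(benzyloxy)-3-methoxyphenyl]-2,2-dimethyl-1,3-dioxan-5-yl)phenyl]methyl}oxolan-2-one, via lithium carboxylate 32 (not isolated), via lithium enolate 33 (not isolated)
Conditions: LiCl, H2O, DMSO, 150 °C
Reagents that add atoms: none
Why: Krapcho demethoxycarbonylation (chloride SN2 at the ester methyl, loss of CO2, protonation of the lactone enolate), with C3 settling under the hot basic conditions to the thermodynamically favoured trans‑3,4‑dibenzyl lactone, that is (3S) next to the fixed (4S).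

Step 16
Reactants: 34 the protected trans lactone
Product: 35 (3S,4S)-3-({4-(benzyloxy)-3-[(1S,2R)-1-[4-(benzyloxy)-3-methoxyphenyl]-1,3-dihydroxypropan-2-yl]-5-methoxyphenyl}methyl)-4-({4-(benzyloxy)-3-[(1S,2S)-1-[4-(benzyloxy)-3-methoxyphenyl]-1,3-dihydroxypropan-2-yl]-5-methoxyphenyl}methyl)oxolan-2-one
Conditions: AcOH/THF/H2O (3:1:1), 45 °C
Reagents that add atoms: none
Why: Acid‑catalysed ketal hydrolysis with a weak acid in water cleaves both acetonides at the ketal carbon while the phenols are still benzylated, so the benzylic carbinols are not ionised and the lactone is untouched.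

Step 17
Reactants: 35 the tetra-O-benzyl tetraol
Product: 36 (3S,4S)-3-({3-[(1S,2R)-1,3-dihydroxy-1-(4-hydroxy-3-methoxyphenyl)propan-2-yl]-4-hydroxy-5-methoxyphenyl}methyl)-4-({3-[(1S,2S)-1,3-dihydroxy-1-(4-hydroxy-3-methoxyphenyl)propan-2-yl]-4-hydroxy-5-methoxyphenyl}methyl)oxolan-2-one
Conditions: H2 (1 atm), 10% Pd/C, EtOAc/MeOH, rt, stopped at full debenzylation
Reagents that add atoms: none
Why: Hydrogenolysis of the four aryl benzyl ethers under neutral conditions is much faster than hydrogenolysis of the free secondary benzylic alcohols, so all stereocentres and hydroxyl groups are kept.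

## Compound list

1 | 5-bromo-2-hydroxy-3-methoxybenzaldehyde | COc1cc(Br)cc(C=O)c1O | starting material
2 | 2-(benzyloxy)-5-bromo-3-methoxybenzaldehyde | COc1cc(Br)cc(C=O)c1OCc1ccccc1 | intermediate
3 | 1-[2-(benzyloxy)-5-bromo-3-methoxyphenyl]-2,2,2-trichloroethan-1-ol (racemic) | COc1cc(Br)cc(C(O)C(Cl)(Cl)Cl)c1OCc1ccccc1 | intermediate
4 | 3-[2-(benzyloxy)-5-bromo-3-methoxyphenyl]-2,2-dichlorooxirane | COc1cc(Br)cc(C2OC2(Cl)Cl)c1OCc1ccccc1 | intermediate
5 | [2-(benzyloxy)-5-bromo-3-methoxyphenyl]acetyl chloride | COc1cc(Br)cc(CC(=O)Cl)c1OCc1ccccc1 | intermediate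
6 | [2-(benzyloxy)-5-bromo-3-methoxyphenyl]acetic acid | COc1cc(Br)cc(CC(=O)O)c1OCc1ccccc1 | intermediate
7 | (S)-4-benzyloxazolidin-2-one | O=C1N[C@@H](Cc2ccccc2)CO1 | starting material
8 | [2-(benzyloxy)-5-bromo-3-methoxyphenyl]acetic pivalic anhydride | COc1cc(Br)cc(CC(=O)OC(=O)C(C)(C)C)c1OCc1ccccc1 | intermediate
9 | (S)-4-benzyl-3-{[2-(benzyloxy)-5-bromo-3-methoxyphenyl]acetyl}oxazolidin-2-one | COc1cc(Br)cc(CC(=O)N2[C@@H](Cc3ccccc3)COC2=O)c1OCc1ccccc1 | intermediate
10 | 4-(benzyloxy)-3-methoxybenzaldehyde | COc1cc(C=O)ccc1OCc1ccccc1 | starting material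
11 | Z-dibutylboron enolate of 9 | CCCCB(CCCC)O/C(=C\c1cc(Br)cc(OC)c1OCc1ccccc1)N1[C@@H](Cc2ccccc2)COC1=O | intermediate
12 | (S)-4-benzyl-3-{(2S,3S)-2-[2-(benzyloxy)-5-bromo-3-methoxyphenyl]-3-[4-(benzyloxy)-3-methoxyphenyl]-3-hydroxypropanoyl}oxazolidin-2-one | O=C(N1[C@@H](Cc2ccccc2)COC1=O)[C@@H](c1cc(Br)cc(OC)c1OCc1ccccc1)[C@H](O)c1ccc(OCc2ccccc2)c(OC)c1 | intermediate
13 | (1S,2R)-2-[2-(benzyloxy)-5-bromo-3-methoxyphenyl]-1-[4-(benzyloxy)-3-methoxyphenyl]propane-1,3-diol | OC[C@@H](c1cc(Br)cc(OC)c1OCc1ccccc1)[C@H](O)c1ccc(OCc2ccccc2)c(OC)c1 | intermediate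
14 | (4S,5R)-5-[2-(benzyloxy)-5-bromo-3-methoxyphenyl]-4-[4-(benzyloxy)-3-methoxyphenyl]-2,2-dimethyl-1,3-dioxane | CC1(C)OC[C@@H](c2cc(Br)cc(OC)c2OCc2ccccc2)[C@@H](c2ccc(OCc3ccccc3)c(OC)c2)O1 | intermediate
15 | aryllithium from 14 (Li in place of Br) | CC1(C)OC[C@@H](c2cc([Li])cc(OC)c2OCc2ccccc2)[C@@H](c2ccc(OCc3ccccc3)c(OC)c2)O1 | intermediate
16 | 4-(benzyloxy)-3-[(4S,5R)-4-[4-(benzyloxy)-3-methoxyphenyl]-2,2-dimethyl-1,3-dioxan-5-yl]-5-methoxybenzaldehyde | CC1(C)OC[C@@H](c2cc(C=O)cc(OC)c2OCc2ccccc2)[C@@H](c2ccc(OCc3ccccc3)c(OC)c2)O1 | intermediate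
17 | {4-(benzyloxy)-3-[(4S,5R)-4-[4-(benzyloxy)-3-methoxyphenyl]-2,2-dimethyl-1,3-dioxan-5-yl]-5-methoxyphenyl}methanol | CC1(C)OC[C@@H](c2cc(CO)cc(OC)c2OCc2ccccc2)[C@@H](c2ccc(OCc3ccccc3)c(OC)c2)O1 | intermediate
18 | (4S,5R)-5-[2-(benzyloxy)-5-(bromomethyl)-3-methoxyphenyl]-4-[4-(benzyloxy)-3-methoxyphenyl]-2,2-dimethyl-1,3-dioxane | CC1(C)OC[C@@H](c2cc(CBr)cc(OC)c2OCc2ccccc2)[C@@H](c2ccc(OCc3ccccc3)c(OC)c2)O1 | intermediate
19 | O-trimethylsilyl ether of 20 | O=C(N1[C@@H](Cc2ccccc2)COC1=O)[C@H](c1cc(Br)cc(OC)c1OCc1ccccc1)[C@H](O[Si](C)(C)C)c1ccc(OCc2ccccc2)c(OC)c1 | intermediate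
20 | (S)-4-benzyl-3-{(2R,3S)-2-[2-(benzyloxy)-5-bromo-3-methoxyphenyl]-3-[4-(benzyloxy)-3-methoxyphenyl]-3-hydroxypropanoyl}oxazolidin-2-one | O=C(N1[C@@H](Cc2ccccc2)COC1=O)[C@H](c1cc(Br)cc(OC)c1OCc1ccccc1)[C@H](O)c1ccc(OCc2ccccc2)c(OC)c1 | intermediate
21 | (1S,2S)-2-[2-(benzyloxy)-5-bromo-3-methoxyphenyl]-1-[4-(benzyloxy)-3-methoxyphenyl]propane-1,3-diol | OC[C@H](c1cc(Br)cc(OC)c1OCc1ccccc1)[C@H](O)c1ccc(OCc2ccccc2)c(OC)c1 | intermediate
22 | (4S,5S)-5-[2-(benzyloxy)-5-bromo-3-methoxyphenyl]-4-[4-(benzyloxy)-3-methoxyphenyl]-2,2-dimethyl-1,3-dioxane | CC1(C)OC[C@H](c2cc(Br)cc(OC)c2OCc2ccccc2)[C@@H](c2ccc(OCc3ccccc3)c(OC)c2)O1 | intermediate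
23 | (S)-2-(chloromethyl)oxirane ((S)-epichlorohydrin) | ClC[C@@H]1CO1 | starting material
24 | dimethyl malonate | COC(=O)CC(=O)OC | starting material
25 | dimethyl 2-{[(2S)-oxiran-2-yl]methyl}propanedioate | COC(=O)C(C[C@H]1CO1)C(=O)OC | intermediate
26 | dimethyl (2S)-2-(hydroxymethyl)cyclopropane-1,1-dicarboxylate (as its sodium alkoxide) | COC(=O)C1(C(=O)OC)C[C@@H]1CO | intermediate
27 | methyl (1R,5S)-2-oxo-3-oxabicyclo[3.1.0]hexane-1-carboxylate | O=C1OC[C@H]2C[C@@]12C(=O)OC | intermediate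
28 | aryllithium from 22 (Li in place of Br) | CC1(C)OC[C@H](c2cc([Li])cc(OC)c2OCc2ccccc2)[C@@H](c2ccc(OCc3ccccc3)c(OC)c2)O1 | intermediate
29 | arylmagnesium bromide from 22 (MgBr in place of Br) | CC1(C)OC[C@H](c2cc([Mg]Br)cc(OC)c2OCc2ccccc2)[C@@H](c2ccc(OCc3ccccc3)c(OC)c2)O1 | intermediate
30 | bromomagnesium enolate of methyl (4S)-4-{[ring B aryl]methyl}-2-oxooxolane-3-carboxylate | COC(=O)C1=C(O[Mg]Br)OC[C@H]1Cc1cc(OC)c(OCc2ccccc2)c([C@H]2COC(C)(C)O[C@@H]2c2ccc(OCc3ccccc3)c(OC)c2)c1 | intermediate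
31 | methyl (3S,4S)-3-{[ring A aryl]methyl}-4-{[ring B aryl]methyl}-2-oxooxolane-3-carboxylate (full name in step 14) | O=C1OC[C@@H](Cc2cc(OC)c(OCc3ccccc3)c([C@H]3COC(C)(C)O[C@@H]3c3ccc(OCc4ccccc4)c(OC)c3)c2)[C@@]1(Cc1cc(OC)c(OCc2ccccc2)c([C@@H]2COC(C)(C)O[C@@H]2c2ccc(OCc3ccccc3)c(OC)c2)c1)C(=O)OC | intermediate
32 | lithium carboxylate of 31 (CO2Li in place of CO2Me) | O=C1OC[C@@H](Cc2cc(OC)c(OCc3ccccc3)c([C@H]3COC(C)(C)O[C@@H]3c3ccc(OCc4ccccc4)c(OC)c3)c2)[C@@]1(Cc1cc(OC)c(OCc2ccccc2)c([C@@H]2COC(C)(C)O[C@@H]2c2ccc(OCc3ccccc3)c(OC)c2)c1)C(=O)[O-].[Li+] | intermediate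
33 | lithium enolate of lactone 34 | [Li]OC1=C(Cc2cc(OC)c(OCc3ccccc3)c([C@@H]3COC(C)(C)O[C@@H]3c3ccc(OCc4ccccc4)c(OC)c3)c2)[C@H](Cc2cc(OC)c(OCc3ccccc3)c([C@H]3COC(C)(C)O[C@@H]3c3ccc(OCc4ccccc4)c(OC)c3)c2)CO1 | intermediate
34 | (3S,4S)-3-{[ring A aryl]methyl}-4-{[ring B aryl]methyl}oxolan-2-one, bis-acetonide tetrabenzyl ether (full name in step 15) | O=C1OC[C@@H](Cc2cc(OC)c(OCc3ccccc3)c([C@H]3COC(C)(C)O[C@@H]3c3ccc(OCc4ccccc4)c(OC)c3)c2)[C@@H]1Cc1cc(OC)c(OCc2ccccc2)c([C@@H]2COC(C)(C)O[C@@H]2c2ccc(OCc3ccccc3)c(OC)c2)c1 | intermediate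
35 | tetra-O-benzyl ether of the target (full name in step 16) | O=C1OC[C@@H](Cc2cc(OC)c(OCc3ccccc3)c([C@@H](CO)[C@H](O)c3ccc(OCc4ccccc4)c(OC)c3)c2)[C@@H]1Cc1cc(OC)c(OCc2ccccc2)c([C@H](CO)[C@H](O)c2ccc(OCc3ccccc3)c(OC)c2)c1 | intermediate
36 | CNP0113972.1 (full name in step 17) | COc1cc([C@@H](O)[C@H](CO)c2cc(C[C@@H]3COC(=O)[C@H]3Cc3cc(OC)c(O)c([C@H](CO)[C@H](O)c4ccc(O)c(OC)c4)c3)cc(OC)c2O)ccc1O | target

## Step count and risk

Total: 17 steps. Longest linear sequence: 13 steps (steps 1–9, then 14–17).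

**Step 10 (anti‑aldol of the arylacetyl imide).** The magnesium‑catalysed reaction has little precedent with α‑aryl acyl groups, and the anti:syn ratio or the α‑centre may erode under Et3N. The fallback sets Cb by a boron syn‑aldol and then corrects the carbinol. Acid 6 is coupled with (R)-4-benzyloxazolidin-2-one (PivCl, Et3N, LiCl) to give the (R)-imide F1. The Bu2BOTf/i-Pr2NEt aldol with 10 gives the (2R,3R) syn adduct F2, and LiBH4 gives the (1R,2S)-diol F3. Boc2O (1 equiv, DMAP cat., −20 °C) carbonates the primary hydroxyl to give the tert-butyl carbonate F4. MsCl/Et3N then activates the benzylic hydroxyl, which is displaced with inversion by the carbonate carbonyl oxygen with loss of isobutene, giving the trans cyclic carbonate F5; the trans ring is also the one expected if the displacement passes through the benzylic cation. K2CO3/MeOH releases diol 21, where the route is rejoined.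

**Step 14 (one‑pot arylation and benzylation).** The magnesium enolate may be too unreactive to build the quaternary centre, or the Grignard may attack a carbonyl. The fallback splits the union and moves the benzylation to a simple lactone enolate. From 22 and 27 the same copper‑catalysed opening is run and quenched with aqueous NH4Cl to isolate the α‑methoxycarbonyl lactone F6. Krapcho demethoxycarbonylation (LiCl, H2O, DMSO, 150 °C) gives the (4S)-4-(arylmethyl)oxolan-2-one F7. LiHMDS, THF, −78 °C, then bromide 18, alkylates trans to the C4 substituent and gives 34 directly, where the route is rejoined.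

**Step 3 (reductive Jocic homologation).** With this electron‑rich, ortho‑substituted aryl carbinol, retro‑addition and borohydride reduction to the benzyl alcohol may compete. The fallback is a Wittig homologation from aldehyde 2. (Methoxymethyl)triphenylphosphonium chloride and KOt-Bu in THF give the enol ether F8 (E/Z mixture). Aqueous HCl/THF gives the arylacetaldehyde F9. Pinnick oxidation (NaClO2, NaH2PO4, 2-methyl-2-butene, t-BuOH/H2O) gives acid 6, where the route is rejoined.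

## Further compounds

F1 | step 10 | (R)-4-benzyl-3-{[2-(benzyloxy)-5-bromo-3-methoxyphenyl]acetyl}oxazolidin-2-one | COc1cc(Br)cc(CC(=O)N2[C@H](Cc3ccccc3)COC2=O)c1OCc1ccccc1
F2 | step 10 | (R)-4-benzyl-3-{(2R,3R)-2-[2-(benzyloxy)-5-bromo-3-methoxyphenyl]-3-[4-(benzyloxy)-3-methoxyphenyl]-3-hydroxypropanoyl}oxazolidin-2-one | O=C(N1[C@H](Cc2ccccc2)COC1=O)[C@H](c1cc(Br)cc(OC)c1OCc1ccccc1)[C@@H](O)c1ccc(OCc2ccccc2)c(OC)c1
F3 | step 10 | (1R,2S)-2-[2-(benzyloxy)-5-bromo-3-methoxyphenyl]-1-[4-(benzyloxy)-3-methoxyphenyl]propane-1,3-diol | OC[C@H](c1cc(Br)cc(OC)c1OCc1ccccc1)[C@@H](O)c1ccc(OCc2ccccc2)c(OC)c1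
F4 | step 10 | (2S,3R)-2-[2-(benzyloxy)-5-bromo-3-methoxyphenyl]-3-[4-(benzyloxy)-3-methoxyphenyl]-3-hydroxypropyl tert-butyl carbonate | CC(C)(C)OC(=O)OC[C@H](c1cc(Br)cc(OC)c1OCc1ccccc1)[C@@H](O)c1ccc(OCc2ccccc2)c(OC)c1
F5 | step 10 | (4S,5S)-5-[2-(benzyloxy)-5-bromo-3-methoxyphenyl]-4-[4-(benzyloxy)-3-methoxyphenyl]-1,3-dioxan-2-one | O=C1OC[C@H](c2cc(Br)cc(OC)c2OCc2ccccc2)[C@@H](c2ccc(OCc3ccccc3)c(OC)c2)O1
F6 | step 14 | methyl (4S)-4-{[4-(benzyloxy)-3-methoxy-5-((4S,5S)-4-[4-(benzyloxy)-3-methoxyphenyl]-2,2-dimethyl-1,3-dioxan-5-yl)phenyl]methyl}-2-oxooxolane-3-carboxylate (C3 epimers) | COC(=O)C1C(=O)OC[C@H]1Cc1cc(OC)c(OCc2ccccc2)c([C@H]2COC(C)(C)O[C@@H]2c2ccc(OCc3ccccc3)c(OC)c2)c1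
F7 | step 14 | (4S)-4-{[4-(benzyloxy)-3-methoxy-5-((4S,5S)-4-[4-(benzyloxy)-3-methoxyphenyl]-2,2-dimethyl-1,3-dioxan-5-yl)phenyl]methyl}oxolan-2-one | O=C1C[C@H](Cc2cc(OC)c(OCc3ccccc3)c([C@H]3COC(C)(C)O[C@@H]3c3ccc(OCc4ccccc4)c(OC)c3)c2)CO1
F8 | step 3 | 2-(benzyloxy)-5-bromo-1-methoxy-3-(2-methoxyethenyl)benzene (E/Z mixture) | COC=Cc1cc(Br)cc(OC)c1OCc1ccccc1
F9 | step 3 | [2-(benzyloxy)-5-bromo-3-methoxyphenyl]acetaldehyde | O=CCc1cc(Br)cc(OC)c1OCc1ccccc1
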